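The chalcone is treated as an opened flavanone. On ring A the acyl-bearing carbon C1' lies between C2' (OMe) and C6' (pyran oxygen); joining the C2' oxygen to the enone β-carbon recreates ring C of naringenin, so all pyran and stereocentre chemistry is done on an enone-free flavanone. The key step then opens ring C by E1cB cleavage of the C2–O1 bond and caps the released O1 phenoxide with iodomethane, giving the (E)-enone and the aryl methyl ether in one operation and deleting the uncontrolled C2 centre. Its precursor is a 7,4'-di-O-MOM flavanone whose ring A carries the (S)-3-hydroxy-2,2-dimethyldihydropyran fused across O5 and C6.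

Key step: step 6

Remark: naringenin is used as the racemate and flavanone C2 is carried as an epimer mixture (no descriptor drawn) until step 6 removes it; the dimethylpyran ring is numbered O1'', C2'' (gem-dimethyl), C3'', C4'' (bonded to flavanone C6).

Step 1
Reactants: 1 (±)-naringenin
Product: 2 7,4'-di-O-MOM-naringenin (5-OH free)
Conditions: MOMCl (2.3 equiv), i-Pr2NEt, CH2Cl2, 0 °C to rt
Reagents that add atoms: chloromethyl methyl ether (MOMCl), COCCl
Why: Selective phenol O-alkylation (MOM acetal formation): the 7-OH and 4'-OH react as ordinary phenols, whereas the 5-OH is held in a hydrogen bond to the C4 carbonyl and should stay free with a hindered amine base at low temperature.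

Step 2
Reactants: 2 7,4'-di-O-MOM-naringenin; 3 3-chloro-3-methylbut-1-yne
Product: 4 5-O-(1,1-dimethylprop-2-ynyl)-7,4'-di-O-MOM-naringenin
Conditions: 3 (1.3 equiv), CuCl2·2H2O (1 mol%), DBU (1.2 equiv), MeCN, 0 °C
Reagents that add atoms: 3-chloro-3-methylbut-1-yne (compound 3), CC(C)(Cl)C#C
Why: Copper-catalysed propargylic O-alkylation of a phenol (a copper acetylide ionises the tertiary chloride and the phenoxide adds to the resulting copper allenylidene at the tertiary carbon): the 5-OH is the only free hydroxyl, and cold, near-stoichiometric base is chosen to limit opening of ring C, which before alkylation would in any case give a symmetric 2',6'-diphenol that recloses to the same ether.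

Step 3
Reactants: 4 5-O-(1,1-dimethylprop-2-ynyl)-7,4'-di-O-MOM-naringenin
Product: 7 7,4'-di-O-MOM pyranoflavanone (2'',2''-dimethyl-2H-pyran fused to ring A at O5/C6), via allenyl phenol 5 (not isolated), via ortho-quinone methide 6 (not isolated)
Conditions: o-xylene, 140 °C
Reagents that add atoms: none
Why: Aryl propargyl ether Claisen rearrangement cascade: the [3,3] shift can deliver the allenyl group only to C6 because the other ortho position C4a is quaternary, tautomerisation gives 5, a 1,5-hydrogen shift gives 6, and oxa-6π electrocyclisation forms the O5–C2'' bond of the chromene under neutral conditions that the MOM acetals tolerate.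

Step 4
Reactants: 7 7,4'-di-O-MOM pyranoflavanone
Product: 8 (3''S,4''S)-3'',4''-epoxide of 7 (mixture of C2 epimers)
Conditions: (S,S)-Jacobsen catalyst [(S,S)-N,N'-bis(3,5-di-tert-butylsalicylidene)cyclohexane-1,2-diaminato]MnCl (4 mol%), 4-phenylpyridine N-oxide (20 mol%), aq NaOCl (pH 11.3, Na2HPO4 buffer), CH2Cl2, 0 °C; crude epoxide passed through basic alumina and used at once
Reagents that add atoms: sodium hypochlorite, [Na+].[O-]Cl
Why: Jacobsen–Katsuki epoxidation: cis-disubstituted 2,2-dimethylchromene alkenes are among the best substrates for the oxo(salen)manganese oxidant, and the (S,S)-ligand is expected, from the established facial preference for this alkene class, to set C3'' and C4'' as (S,S) by catalyst control regardless of the remote C2 centre.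

Step 5
Reactants: 8 (3''S,4''S)-epoxide
Product: 9 (3''S)-3''-hydroxy-2'',2''-dimethyl-3'',4''-dihydropyranoflavanone 7,4'-di-MOM ether (mixture of C2 epimers)
Conditions: H2 (1 atm), 10% Pd/C, NaHCO3 (solid), EtOAc, rt
Reagents that add atoms: none
Why: Catalytic hydrogenolysis of a benzylic epoxide: palladium cleaves only the strained benzylic C4''–O bond, so C3'' keeps its oxygen and its (S) configuration, while the absence of an enone and the neutral, bicarbonate-buffered medium should spare the deactivated aryl ketone, the C2–O1 benzylic ether and the MOM acetals.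

Step 6
Reactants: 9 (3''S)-hydroxy-dihydropyranoflavanone di-MOM ether; 10 iodomethane
Product: 12 di-O-MOM chalcone (2E)-1-[(3S)-3-hydroxy-7-methoxy-5-(methoxymethoxy)-2,2-dimethylchroman-8-yl]-3-[4-(methoxymethoxy)phenyl]prop-2-en-1-one, via chalcone potassium phenoxide 11 (not isolated)
Conditions: MeI (3 equiv), K2CO3 (3 equiv), DMF, rt to 40 °C
Reagents that add atoms: iodomethane (compound 10), CI
Why: Retro-oxa-Michael (E1cB) ring opening with alkylative trapping: carbonate reversibly removes a C3 proton next to the C4 ketone, the enolate expels the O1 aryloxide (C2–O1 cleavage) to give chalcone phenoxide 11, and SN2 methylation by iodomethane is irreversible, so the unfavourable flavanone–chalcone equilibrium is drained completely. The closest known reaction type is the carbonate/alkyl halide conversion of flavanones into 2'-alkoxychalcones. No ring is closed; ring C is opened. No stereocentre is created: C2 becomes sp2, so both C2 epimers of 9 converge on one compound, C3'' is untouched, and the (E) geometry follows from expulsion through the conformer with the 2-aryl group equatorial (aryl anti to C4) and from thermodynamic preference. The selectivity needed is methylation only at the released oxygen, which is secured because the other two phenols are MOM-capped, carbonate does not ionise the secondary C3'' alcohol, unimolecular aryloxide loss should outrun bimolecular C-methylation of the enolate, and the product has no free ortho phenol with which to reclose.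

Step 7
Reactants: 12 di-O-MOM chalcone
Product: 13 target CNP0122093.2 (2E)-1-[(3S)-3,5-dihydroxy-7-methoxy-2,2-dimethylchroman-8-yl]-3-(4-hydroxyphenyl)prop-2-en-1-one
Conditions: conc. HCl (cat.), MeOH, 40 °C
Reagents that add atoms: none
Why: Acid-catalysed acetal exchange (MOM removal): both aryl MOM acetals are transferred to methanol as dimethoxymethane under mild acid, while the aryl methyl ether, the chroman ether, the secondary alcohol and the enone should persist, the chalcone being unable to cyclise because both ortho oxygens of the acyl-bearing carbon are etherified.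

Compound list
1 | (±)-naringenin, 5,7-dihydroxy-2-(4-hydroxyphenyl)chroman-4-one | O=C1CC(c2ccc(O)cc2)Oc2cc(O)cc(O)c12 | starting material
2 | 7,4'-di-O-MOM-naringenin, 5-hydroxy-7-(methoxymethoxy)-2-[4-(methoxymethoxy)phenyl]chroman-4-one | O=C1CC(c2ccc(OCOC)cc2)Oc2cc(OCOC)cc(O)c12 | intermediate
3 | 3-chloro-3-methylbut-1-yne | CC(C)(Cl)C#C | starting material
4 | 5-O-(1,1-dimethylprop-2-ynyl)-7,4'-di-O-MOM-naringenin | O=C1CC(c2ccc(OCOC)cc2)Oc2cc(OCOC)cc(OC(C)(C)C#C)c12 | intermediate
5 | allenyl phenol: 5-hydroxy-6-(3-methylbuta-1,2-dienyl)-7,4'-di-O-MOM-flavanone | O=C1CC(c2ccc(OCOC)cc2)Oc2cc(OCOC)c(C=C=C(C)C)c(O)c12 | intermediate (not isolated)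
6 | ortho-quinone methide: ring A dienone with C5=O and exocyclic 6-(3-methylbut-2-enylidene) | O=C1CC(c2ccc(OCOC)cc2)OC2=C1C(=O)C(=CC=C(C)C)C(OCOC)=C2 | intermediate (not isolated)
7 | 7,4'-di-O-MOM pyranoflavanone: 2'',2''-dimethyl-2H-pyran fused to ring A (C6–CH=CH–C(CH3)2–O–C5) | O=C1CC(c2ccc(OCOC)cc2)Oc2cc(OCOC)c3C=CC(C)(C)Oc3c12 | intermediate
8 | (3''S,4''S)-3'',4''-epoxide of 7, mixture of C2 epimers | O=C1CC(c2ccc(OCOC)cc2)Oc2cc(OCOC)c3[C@@H]4O[C@@H]4C(C)(C)Oc3c12 | intermediate
9 | (3''S)-3''-hydroxy-2'',2''-dimethyl-3'',4''-dihydropyranoflavanone 7,4'-di-MOM ether, mixture of C2 epimers | O=C1CC(c2ccc(OCOC)cc2)Oc2cc(OCOC)c3C[C@H](O)C(C)(C)Oc3c12 | intermediate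
10 | iodomethane | CI | starting material
11 | ring-opened (E)-chalcone potassium 2'-phenoxide of 9 | [K+].[O-]c1cc(OCOC)c2c(c1C(=O)/C=C/c1ccc(OCOC)cc1)OC(C)(C)[C@@H](O)C2 | intermediate (not isolated)
12 | (2E)-1-[(3S)-3-hydroxy-7-methoxy-5-(methoxymethoxy)-2,2-dimethylchroman-8-yl]-3-[4-(methoxymethoxy)phenyl]prop-2-en-1-one | COc1cc(OCOC)c2c(c1C(=O)/C=C/c1ccc(OCOC)cc1)OC(C)(C)[C@@H](O)C2 | intermediate
13 | (2E)-1-[(3S)-3,5-dihydroxy-7-methoxy-2,2-dimethylchroman-8-yl]-3-(4-hydroxyphenyl)prop-2-en-1-one (CNP0122093.2) | COc1cc(O)c2c(c1C(=O)/C=C/c1ccc(O)cc1)OC(C)(C)[C@@H](O)C2 | target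

Total step count: 7. Longest linear sequence: 7 steps, from naringenin 1 to target 13.

Steps most likely to fail

Step 2. The hydrogen-bonded, flanked 5-phenoxide may be etherified only slowly. Base-induced opening of ring C in the product already formed, followed by a second propargylation of the freed phenoxide, could then compete. The fallback sets out from 2 and returns at 7, bypassing 4, by an ortho-directed phenol–enal chromene annulation. Compound 2 is converted into its titanium phenoxide with Ti(OEt)4 in toluene and heated at reflux with 3-methylbut-2-enal. Delivery of the aldehyde to C6, the only free ortho carbon, should give the ortho-hydroxybenzylic carbinol F1 (not isolated). Loss of water leads to quinone methide 6, and the same oxa-6π closure gives 7.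

Step 4. Oxygen transfer may show insufficient facial selectivity, and this step is the only source of the C3'' configuration. The acid-sensitive benzylic epoxide may also be lost during handling, or ring A may be chlorinated at C8 by hypochlorite. The fallback sets out from 7 and comes back at 12 through a racemic series and a classical resolution after C2 has been erased.
- Dimethyldioxirane in acetone at 0 °C should give the racemic cis-epoxide F2.
- H2 with 10% Pd/C in EtOAc gives the racemic alcohol F3.
- MeI and K2CO3 in DMF open ring C through the racemic chalcone potassium phenoxide F4 (not isolated) to the racemic di-O-MOM chalcone F5.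
- Acylation with (1S)-(−)-camphanic chloride, pyridine and DMAP in CH2Cl2 gives two diastereomeric esters, separable by chromatography or crystallisation: the camphanate of the (S)-alcohol F6 and the camphanate of the (R)-alcohol F7, which is set aside.
- Methanolysis of F6 with K2CO3 in MeOH at rt releases 12.

Step 5. Traces of acid on the catalyst may rearrange the epoxide to the C3'' ketone, whose reduction would not be stereocontrolled and would erode enantiopurity. Over-reduction at the C2–O1 benzylic ether or at the C4 ketone is also possible. The fallback sets out from 8 and returns at 9 by a two-stage, non-catalytic removal of the C4'' oxygen. Thiophenol with catalytic Et3N in CH2Cl2 at 0 °C should open the epoxide at the benzylic C4'' with inversion, giving the trans hydroxy sulfide F8. Radical desulfurisation with Bu3SnH and AIBN in toluene at 90 °C then cleaves the benzylic C–S bond to give 9, with C3'' untouched.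

Further compounds
F1 | step 2 | 5-hydroxy-6-(1-hydroxy-3-methylbut-2-enyl)-7,4'-di-O-MOM-flavanone (carbinol adduct, not isolated) | O=C1CC(c2ccc(OCOC)cc2)Oc2cc(OCOC)c(C(O)C=C(C)C)c(O)c12
F2 | step 4 | racemic cis-3'',4''-epoxide of 7 (all stereoisomers) | O=C1CC(c2ccc(OCOC)cc2)Oc2cc(OCOC)c3C4OC4C(C)(C)Oc3c12
F3 | step 4 | racemic 3''-hydroxy-2'',2''-dimethyl-3'',4''-dihydropyranoflavanone 7,4'-di-MOM ether | O=C1CC(c2ccc(OCOC)cc2)Oc2cc(OCOC)c3CC(O)C(C)(C)Oc3c12
F4 | step 4 | racemic ring-opened (E)-chalcone potassium 2'-phenoxide (not isolated) | [K+].[O-]c1cc(OCOC)c2c(c1C(=O)/C=C/c1ccc(OCOC)cc1)OC(C)(C)C(O)C2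
F5 | step 4 | racemic di-O-MOM chalcone (racemate of 12) | COc1cc(OCOC)c2c(c1C(=O)/C=C/c1ccc(OCOC)cc1)OC(C)(C)C(O)C2
F6 | step 4 | (1S,4R)-camphanate ester of the (3S)-alcohol 12 | COc1cc(OCOC)c2c(c1C(=O)/C=C/c1ccc(OCOC)cc1)OC(C)(C)[C@@H](OC(=O)[C@@]13CC[C@@](C)(C(=O)O1)C3(C)C)C2
F7 | step 4 | (1S,4R)-camphanate ester of the (3R)-alcohol (enantiomer of 12) | COc1cc(OCOC)c2c(c1C(=O)/C=C/c1ccc(OCOC)cc1)OC(C)(C)[C@H](OC(=O)[C@@]13CC[C@@](C)(C(=O)O1)C3(C)C)C2
F8 | step 5 | (3''R,4''R)-trans-3''-hydroxy-4''-(phenylsulfanyl)-2'',2''-dimethyl-3'',4''-dihydropyranoflavanone 7,4'-di-MOM ether | O=C1CC(c2ccc(OCOC)cc2)Oc2cc(OCOC)c3[C@@H](Sc4ccccc4)[C@H](O)C(C)(C)Oc3c12
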